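## Structural features

Tomentodiplacone B is a (2S)-flavanone. Benzene ring A (C4a, C5–C8, C8a) is fused to the dihydro-γ-pyranone ring C (O1, C2, C3, C4=O), and ring B (4-hydroxy-3-methoxyphenyl) is attached to C2 through the single bond C2–C1'. Ring A is a fully differentiated phloroglucinol: O1 sits on C8a, a hydroxyl chelated to the C4 carbonyl on C5, a free hydroxyl on C7, hydrogen on C8, and a C10 chain on C6 between the two hydroxyls. The chain is (2E,5E)-7-hydroxy-3,7-dimethylocta-2,5-dienyl, a skipped diene made of a trisubstituted E alkene (C2''=C3''), a doubly allylic CH2 (C4''), a disubstituted E alkene (C5''=C6'') and a tertiary allylic alcohol (C7''). C2 is the only stereocentre and has no stereogenic neighbour, but it is benzylic, β to the ketone and bonded to a phenoxide leaving group, so base or heat opens ring C by retro-oxa-Michael reaction to the achiral chalcone. That opening racemises C2, and because re-closure can use O5 instead of O1 it also moves the chain from C6 to C8. The tertiary allylic alcohol ionises in acid, which excludes acetal protecting groups and Lewis-acidic ring closures late in the route, and the phenols and C4'' are sensitive to oxidants. The real difficulty is therefore one of order: a base-labile stereocentre, an acid-labile carbinol and the C6 (not C8) position of the chain must all be correct at the same time. The key step exploits that C2 is the β-carbon of the C2–C3–C4=O unit of ring C and holds ring B by one bond only. Without ring B, ring C is the flat, achiral γ-pyrone of a chromone, which resists ring opening and whose C2=C3 bond is a Michael acceptor.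

## Logic of the disconnections

**18 from 17.** Bonds cut: O5–Si, O7–Si and O4'–Si. The last operation acts on a compound that carries both the base-labile C2 and the acid-labile C7'' carbinol, so it must run near neutrality, and phenolic silyl ethers fall to buffered fluoride. The skeletal gain is small but the gain in safety is large, because 17 has no free phenol and therefore no phenoxide that could push ring C open. Demand: each phenoxide must be protonated as it forms.

**17 from 16 and 10 (key disconnection).** Bond cut: C2–C1', between ring C and ring B. In one sentence, the route is the enantioselective conjugate arylation of C2 of 16 by 10. That sentence does not fit the chalcone route, where C2–C1' is never made because it arrives with the aldehyde. The new bond is a C–C bond that cannot revert, whereas O1–C2 closure is the reverse of the racemisation pathway. The only stereocentre, ring B and a third of the heavy atoms disappear at once. What remains is achiral and flat, with O1 locked in a γ-pyrone, so all harsh chemistry can be done where neither racemisation nor C6-to-C8 migration is possible. Demand: the catalyst must tell the two faces of C2=C3 apart, ignore two isolated alkenes and a tertiary alcohol, and work without base or heat.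

**16 from 15 and 5.** Bond cut: C6–C1''. The complete chain, with both alkene geometries and the carbinol already in place, is joined to ring A in one neutral step. The polarity (aryl nucleophile, allyl electrophile) is chosen because a π-allyl complex made by ionisation keeps the E geometry, whereas an allyl-metal reagent can lose it through its tertiary σ-isomer. The gain is a convergent split into a C10 piece and a bicyclic core. Demand: coupling at the primary terminus, retention at C2''=C3'', and no ionisation at C7''.

**15 from 14.** Bond cut: C6–Sn, exchanged for C6–I. Tin gives a neutral, proton-tolerant aryl nucleophile that coexists with the γ-pyrone carbonyl, which lithium or magnesium would attack. Demand: metal exchange at a site flanked by two silyloxy groups.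

**14 from 13, and 13 from 12.** Bonds cut: O5–Si, then C6–I. The C6/C8 question is answered here, on the smallest possible compound. The free chelated 5-OH is the control element, so iodination comes before silylation of O5. This turns a regiochemical problem of the whole target into a single SEAr step. Demand: attack at C6 only and mono-iodination.

**12 from 11.** Bond cut: O7–Si. The acidic, unchelated 7-OH is masked while the chelated 5-OH stays free to direct the next step. Demand: chemoselectivity between two phenols, which the chelate provides.

**5 from 2, and 2 from 1.** The C7''–OH bond and the C5''=C6'' alkene are traced back, through the C6''–C7'' epoxide, to the C6''=C7'' alkene of 1. The whole carbon chain and the E C2''=C3'' alkene are bought, and only a 1,3-transposition with oxygenation has to be carried out. Demand: reaction at the distal alkene only, and E-selective elimination away from C7''.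

**10 from 7, and 7 from 6.** Bonds cut: C1'–B and O4'–Si. This is a standard halogen–metal exchange and borylation. Demand: no silyl migration, which the para relation of lithium and the silyloxy group secures.

## Other disconnections considered

**Alternative 1:** The cut is O1–C2 of ring C, then the Cα=Cβ bond of the 2'-hydroxychalcone A1. The forward key step is a Claisen–Schmidt condensation followed by catalytic asymmetric intramolecular oxa-Michael closure. This is the first plan that comes to mind. In A1 both ortho hydroxyls (the future O1 and O5) can close, so C6 against C8 is decided only by additional differential protection of ring A. The closure is the microscopic reverse of the racemisation pathway, so with no extra activating group at C3 the catalyst works against an equilibrium and the configuration stays at risk for as long as catalyst and product are together. The aldol step also needs strong base on a polyphenol. The chosen plan forms an irreversible C–C bond at C2 and has O1 fixed from its first compound.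

**Alternative 2:** The cut is C6–C1'', with the chain first parked on the future O1. The forward key step is a tandem aromatic Claisen–Cope (para-Claisen) rearrangement of the aryl allyl ether A2 to the acetophenone A3. The topology is attractive, because C6 is para to O1 and the rearrangement frees exactly the phenol that must later close ring C. However, the C2''=C3'' alkene is destroyed in the first [3,3] shift and rebuilt in the second through a chair in which CH3 and CH2R on C3'' differ little in size, so an E/Z mixture is expected. The temperature such rearrangements need should dehydrate the tertiary allylic alcohol. C2 would still be left to the chalcone closure of Alternative 1.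

**Alternative 3:** The cuts are C4a–C5 and C8–C8a, so ring A is built last. The forward key step is a Diels–Alder/aromatisation between the enantiopure bromodihydropyranone A4, available by a catalytic asymmetric hetero-Diels–Alder reaction and α-bromination, and the 2-alkylated bis(silyloxy)ketene-acetal diene A5. The polarity matches (nucleophilic C8 terminus to the β-carbon C8a), and C6 is fixed by connectivity. But A4 is a donor-substituted, poor dienophile. In the cycloadduct C8a–H is not acidic while C8–H, α to the unveiled C7 carbonyl, is. The easiest aromatising elimination should therefore expel O1 (β-alkoxy elimination) rather than HBr, which opens ring C and removes the oxygen from C8a. The step count would be no lower than in the chosen plan.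

Key step: step 10

**Remarks on the chemistry.** Compounds 1, 6 and 11 are taken as catalogue compounds. Catalyst-bound palladium and rhodium species of catalytic cycles are described in words and carry no number. Locants follow flavanone numbering (ring B primed, chain doubly primed) throughout.

## Steps

Step 1
Reactants: 1 geranyl acetate
Product: 2 6,7-epoxygeranyl acetate (racemic)
Conditions: mCPBA (1.0 equiv), CH2Cl2, 0 °C
Reagents that add atoms: mCPBA (3-chloroperoxybenzoic acid), O=C(OO)c1cccc(Cl)c1
Why: Prilezhaev epoxidation; the distal trisubstituted alkene is the more electron-rich one because the proximal alkene is deactivated by the allylic acetoxy group. The new stereocentre is racemic and is erased in step 2.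

Step 2
Reactants: 2 6,7-epoxygeranyl acetate (racemic)
Product: 5 (2E,5E)-7-hydroxy-3,7-dimethylocta-2,5-dien-1-yl acetate, via hydroxyselenide 3 (not isolated), via selenoxide 4 (not isolated)
Conditions: (PhSe)2 (0.55 equiv), NaBH4, EtOH, 0 to 60 °C; then THF, 30% H2O2, 0 °C to rt
Reagents that add atoms: none
Why: Organoselenium epoxide-to-allylic-alcohol transposition: phenylselenide opens the epoxide by SN2 at the less substituted carbon, and oxidation gives selenoxide 4. Its syn elimination can only use the C5 hydrogens because C7 bears none, and the less crowded transition state should give the E alkene.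

Step 3
Reactants: 6 4-bromo-2-methoxyphenol
Product: 7 (4-bromo-2-methoxyphenoxy)(tert-butyl)dimethylsilane
Conditions: TBSCl (1.1 equiv), imidazole (2.2 equiv), DMF, rt
Reagents that add atoms: tert-butyldimethylsilyl chloride, CC(C)(C)[Si](C)(C)Cl
Why: Standard imidazole-promoted silylation of an unhindered phenol.

Step 4
Reactants: 7 (4-bromo-2-methoxyphenoxy)(tert-butyl)dimethylsilane
Product: 10 [4-(tert-butyldimethylsilyloxy)-3-methoxyphenyl]boronic acid, via aryllithium 8 (not isolated), via lithium triisopropyl arylborate 9 (not isolated)
Conditions: n-BuLi (1.05 equiv), THF, −78 °C; B(OiPr)3 (1.5 equiv), −78 °C to rt; 1 M HCl, 0 °C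
Reagents that add atoms: triisopropyl borate, CC(C)OB(OC(C)C)OC(C)C; water, O
Why: Bromine–lithium exchange, borylation and hydrolysis. Lithium is para to the silyloxy group, so no O-to-C silyl shift is possible, and brief cold dilute acid leaves the aryl silyl ether intact.

Step 5
Reactants: 11 5,7-dihydroxy-4H-chromen-4-one
Product: 12 7-(tert-butyldimethylsilyloxy)-5-hydroxy-4H-chromen-4-one
Conditions: TBSCl (1.05 equiv), imidazole (2 equiv), DMF, 0 °C
Reagents that add atoms: tert-butyldimethylsilyl chloride, CC(C)(C)[Si](C)(C)Cl
Why: Chemoselective silylation: the 7-OH is the acidic, unchelated phenol, while the 5-OH is held in the hydrogen bond to the C4 carbonyl and resists TBSCl.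

Step 6
Reactants: 12 7-(tert-butyldimethylsilyloxy)-5-hydroxy-4H-chromen-4-one
Product: 13 7-(tert-butyldimethylsilyloxy)-5-hydroxy-6-iodo-4H-chromen-4-one
Conditions: NIS (1.05 equiv), DMF, rt, dark
Reagents that add atoms: N-iodosuccinimide, O=C1CCC(=O)N1I
Why: Electrophilic aromatic iodination under neutral conditions, a reaction type that goes ortho to the chelated 5-OH in 5-hydroxy-7-alkoxy-flavones and -chromones. The O5–H···O=C4 chelate fixes the C4a=C5 bond, which leaves C6=C7 as an enol-ether-like bond polarised by O7 towards C6, whereas C8 depends on O1, whose lone pair is drained by the pyrone carbonyl. C3 of ring C is far less nucleophilic than the trioxygenated ring A.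

Step 7
Reactants: 13 7-(tert-butyldimethylsilyloxy)-5-hydroxy-6-iodo-4H-chromen-4-one
Product: 14 5,7-bis(tert-butyldimethylsilyloxy)-6-iodo-4H-chromen-4-one
Conditions: TBSOTf (1.5 equiv), 2,6-lutidine (2.5 equiv), CH2Cl2, 0 °C to rt
Reagents that add atoms: tert-butyldimethylsilyl triflate, CC(C)(C)[Si](C)(C)OS(=O)(=O)C(F)(F)F
Why: Silyl triflate with a hindered base is the standard answer to a chelated, flanked phenol. It is done here so that no acidic proton can later protodestannylate 15 and no tertiary alcohol competes for the reagent.

Step 8
Reactants: 14 5,7-bis(tert-butyldimethylsilyloxy)-6-iodo-4H-chromen-4-one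
Product: 15 5,7-bis(tert-butyldimethylsilyloxy)-6-(trimethylstannyl)-4H-chromen-4-one
Conditions: (Me3Sn)2 (1.3 equiv), Pd(PPh3)4 (5 mol %), toluene, 100 °C
Reagents that add atoms: hexamethylditin, C[Sn](C)(C)[Sn](C)(C)C
Why: Palladium-catalysed iodine–tin exchange with a distannane (oxidative addition, Sn–Sn transmetalation, reductive elimination); it is neutral, so the aryl silyl ethers and the γ-pyrone survive. Trimethyltin is preferred to tributyltin because the site lies between two silyloxy groups.

Step 9
Reactants: 15 5,7-bis(tert-butyldimethylsilyloxy)-6-(trimethylstannyl)-4H-chromen-4-one; 5 (2E,5E)-7-hydroxy-3,7-dimethylocta-2,5-dien-1-yl acetate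
Product: 16 5,7-bis(tert-butyldimethylsilyloxy)-6-[(2E,5E)-7-hydroxy-3,7-dimethylocta-2,5-dien-1-yl]-4H-chromen-4-one
Conditions: 5 (1.2 equiv), Pd2(dba)3 (2.5 mol %), LiCl (3 equiv), DMF, 25–40 °C
Reagents that add atoms: none
Why: Stille-type coupling of an allylic acetate with an arylstannane under phosphine-free Pd(0)/LiCl. Ionisation of the primary acetate gives the syn π-allyl complex over C1''–C3'', the electron-rich aryl group passes from tin to palladium, and reductive elimination occurs at the unsubstituted terminus C1''; the E geometry is kept because syn/anti exchange would need a σ-bond at the tertiary C3''. The tertiary alcohol has no leaving group under these neutral conditions, and the remote C5''=C6'' alkene is not involved.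

Step 10
Reactants: 16 5,7-bis(tert-butyldimethylsilyloxy)-6-[(2E,5E)-7-hydroxy-3,7-dimethylocta-2,5-dien-1-yl]-4H-chromen-4-one; 10 [4-(tert-butyldimethylsilyloxy)-3-methoxyphenyl]boronic acid
Product: 17 (2S)-5,7-bis(tert-butyldimethylsilyloxy)-2-[4-(tert-butyldimethylsilyloxy)-3-methoxyphenyl]-6-[(2E,5E)-7-hydroxy-3,7-dimethylocta-2,5-dien-1-yl]-2,3-dihydro-4H-chromen-4-one
Conditions: [Rh(OH)(cod)]2 (2.5 mol %), (S)-MeO-F12-BIPHEP [(S)-2,2'-bis{bis(3,4,5-trifluorophenyl)phosphino}-6,6'-dimethoxybiphenyl] (5.5 mol %), 10 (2.5 equiv, in portions), toluene/H2O 10:1, 25 °C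
Reagents that add atoms: none
Why: Hayashi–Miyaura asymmetric 1,4-addition, a reaction type established on chromones: the hydroxorhodium complex takes the aryl group from 10 by transmetalation, the aryl–Rh(I) species binds C2=C3 of 16 and inserts it syn so that aryl goes to C2 and rhodium to C3 (oxa-π-allyl enolate), and water protonates C3 and returns Rh–OH. No ring is closed; ring C is already in place and only changes from a flat γ-pyrone into the dihydropyranone. The single new stereocentre C2 is controlled by the ligand alone: in the quadrant model of (S)-biaryl diphosphines the enone should bind so that aryl reaches the Re face of C2 (O1 > C3 > H), the same spatial sense that leads to (S)-3-arylcyclohexanones and here to 2S, which is to be confirmed on the first sample with the ligand antipode at hand. Regioselectivity (C2 against C4) follows from the soft aryl–rhodium nucleophile and from the 5-silyloxy group that screens the carbonyl, which should also block a second, 1,2-addition to 17. Chemoselectivity against the two chain alkenes rests on the need of aryl–Rh(I) for a carbonyl-conjugated alkene, and the free tertiary alcohol is only a spectator. The electron-poor ligand makes rhodium π-acidic enough for this donor-substituted acceptor at room temperature, which should keep protodeboronation of 10 and β-aryloxide elimination from the rhodium enolate (ring opening, the racemisation channel) slower than protonation. O5 must be silylated because a free chelated 5-OH would bind rhodium like an acetylacetonate and slow the transmetalation.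

Step 11
Reactants: 17 (2S)-5,7-bis(tert-butyldimethylsilyloxy)-2-[4-(tert-butyldimethylsilyloxy)-3-methoxyphenyl]-6-[(2E,5E)-7-hydroxy-3,7-dimethylocta-2,5-dien-1-yl]-2,3-dihydro-4H-chromen-4-one
Product: 18 tomentodiplacone B
Conditions: TBAF (3.3 equiv), AcOH (4 equiv), THF, 0 °C
Reagents that add atoms: none
Why: Fluoride cleavage of aryl silyl ethers, fast at 0 °C because phenoxides leave silicon readily. Acetic acid protonates each phenoxide as it forms, so neither retro-oxa-Michael opening of ring C (C2 stays S, the chain stays on C6) nor ionisation of the tertiary allylic alcohol should occur.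

## Compound list

1 | geranyl acetate | CC(=O)OC/C=C(\C)CCC=C(C)C | starting material
2 | 6,7-epoxygeranyl acetate, (2E)-5-(3,3-dimethyloxiran-2-yl)-3-methylpent-2-en-1-yl acetate (racemic) | CC(=O)OC/C=C(\C)CCC1OC1(C)C | intermediate
3 | (2E)-7-hydroxy-3,7-dimethyl-6-(phenylselanyl)oct-2-en-1-yl acetate (racemic, not isolated) | CC(=O)OC/C=C(\C)CCC([Se]c1ccccc1)C(C)(C)O | intermediate
4 | (2E)-7-hydroxy-3,7-dimethyl-6-(phenylseleninyl)oct-2-en-1-yl acetate (stereoisomer mixture, not isolated) | CC(=O)OC/C=C(\C)CCC([Se](=O)c1ccccc1)C(C)(C)O | intermediate
5 | (2E,5E)-7-hydroxy-3,7-dimethylocta-2,5-dien-1-yl acetate | CC(=O)OC/C=C(\C)C/C=C/C(C)(C)O | intermediate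
6 | 4-bromo-2-methoxyphenol | COc1cc(Br)ccc1O | starting material
7 | (4-bromo-2-methoxyphenoxy)(tert-butyl)dimethylsilane | COc1cc(Br)ccc1O[Si](C)(C)C(C)(C)C | intermediate
8 | [4-(tert-butyldimethylsilyloxy)-3-methoxyphenyl]lithium (not isolated) | COc1cc([Li])ccc1O[Si](C)(C)C(C)(C)C | intermediate
9 | lithium [4-(tert-butyldimethylsilyloxy)-3-methoxyphenyl]triisopropoxyborate (not isolated) | [Li+].COc1cc([B-](OC(C)C)(OC(C)C)OC(C)C)ccc1O[Si](C)(C)C(C)(C)C | intermediate
10 | [4-(tert-butyldimethylsilyloxy)-3-methoxyphenyl]boronic acid | COc1cc(B(O)O)ccc1O[Si](C)(C)C(C)(C)C | intermediate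
11 | 5,7-dihydroxy-4H-chromen-4-one | O=c1ccoc2cc(O)cc(O)c12 | starting material
12 | 7-(tert-butyldimethylsilyloxy)-5-hydroxy-4H-chromen-4-one | O=c1ccoc2cc(O[Si](C)(C)C(C)(C)C)cc(O)c12 | intermediate
13 | 7-(tert-butyldimethylsilyloxy)-5-hydroxy-6-iodo-4H-chromen-4-one | O=c1ccoc2cc(O[Si](C)(C)C(C)(C)C)c(I)c(O)c12 | intermediate
14 | 5,7-bis(tert-butyldimethylsilyloxy)-6-iodo-4H-chromen-4-one | O=c1ccoc2cc(O[Si](C)(C)C(C)(C)C)c(I)c(O[Si](C)(C)C(C)(C)C)c12 | intermediate
15 | 5,7-bis(tert-butyldimethylsilyloxy)-6-(trimethylstannyl)-4H-chromen-4-one | O=c1ccoc2cc(O[Si](C)(C)C(C)(C)C)c([Sn](C)(C)C)c(O[Si](C)(C)C(C)(C)C)c12 | intermediate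
16 | 5,7-bis(tert-butyldimethylsilyloxy)-6-[(2E,5E)-7-hydroxy-3,7-dimethylocta-2,5-dien-1-yl]-4H-chromen-4-one | O=c1ccoc2cc(O[Si](C)(C)C(C)(C)C)c(C/C=C(\C)C/C=C/C(C)(C)O)c(O[Si](C)(C)C(C)(C)C)c12 | intermediate
17 | (2S)-5,7-bis(tert-butyldimethylsilyloxy)-2-[4-(tert-butyldimethylsilyloxy)-3-methoxyphenyl]-6-[(2E,5E)-7-hydroxy-3,7-dimethylocta-2,5-dien-1-yl]-2,3-dihydro-4H-chromen-4-one | COc1cc([C@@H]2CC(=O)c3c(cc(O[Si](C)(C)C(C)(C)C)c(C/C=C(\C)C/C=C/C(C)(C)O)c3O[Si](C)(C)C(C)(C)C)O2)ccc1O[Si](C)(C)C(C)(C)C | intermediate
18 | tomentodiplacone B, (2S)-5,7-dihydroxy-2-(4-hydroxy-3-methoxyphenyl)-6-[(2E,5E)-7-hydroxy-3,7-dimethylocta-2,5-dien-1-yl]-2,3-dihydro-4H-chromen-4-one | COc1cc([C@@H]2CC(=O)c3c(cc(O)c(C/C=C(\C)C/C=C/C(C)(C)O)c3O)O2)ccc1O | target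

## Step count and least certain steps

Total step count: 11.

Longest linear sequence: 7 steps (11 → 12 → 13 → 14 → 15 → 16 → 17 → 18, steps 5–11). The chain branch (steps 1–2) joins at step 9, and the boronic acid branch (steps 3–4) joins at step 10.

**Step 10 (key step).**
- Risk: insertion of the donor-rich C2=C3 bond may be slow, so that protodeboronation of the electron-rich boronic acid outruns the addition. Facial discrimination may be incomplete. β-Aryloxide elimination from the rhodium enolate would open ring C and erode the configuration.
- Fallback: the stereocentre is set by resolution instead of by asymmetric C–C bond formation. It sets out from 16 and 10, which are joined with the phosphine-free and more active [Rh(OH)(cod)]2 in dioxane/H2O to the racemic tris-silyl flavanone F1. F1 then undergoes kinetic resolution by Noyori-type asymmetric transfer hydrogenation (Cp*Rh–TsDPEN, HCO2H/Et3N, EtOAc, rt) with the catalyst antipode matched to the (2R)-ketone. That ketone is reduced to the (2R,4R)-cis-flavan-4-ol F2 while the (2S)-ketone remains. Chromatography brings the route back at 17.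

**Step 9.**
- Risk: transmetalation may be slow because tin sits between two silyloxy groups. This gives the π-allyl complex time for β-hydride loss towards a triene. The very electron-rich ring may also protodestannylate on traces of acid.
- Fallback: the chain is joined at C4''–C5'' instead of C6–C1''. It sets out from 14. Stille coupling with commercial tributyl(3-methylbut-2-enyl)stannane (Pd(PPh3)4, DMF, 90 °C), whose symmetrical terminus removes the geometry question, should give the 6-prenylchromone F3. Catalytic SeO2 with t-BuOOH oxidises the E methyl group to the (E)-allylic alcohol F4, and Ac2O/pyridine gives the allylic acetate F5. (E)-2-Methyl-4-(tributylstannyl)but-3-en-2-ol F6, made by hydrostannation of 2-methylbut-3-yn-2-ol (Bu3SnH, AIBN), is coupled with F5 under the conditions of step 9 at the primary terminus. The route comes back at 16.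

**Step 6.**
- Risk: attack at C8 or a second iodination may compete if the chelate control is weaker on the chromone than expected, and the 7-O-silyl group may be partly lost.
- Fallback: C6 is fixed by pericyclic topology instead of SEAr selectivity. It sets out from 12. Mitsunobu reaction with allyl alcohol gives the 5-O-allyl ether F7. Aromatic Claisen rearrangement (PhNEt2, 190 °C) can only reach C6, the single free ortho position of O5, and gives the 6-allyl-5-hydroxychromone F8. TBSOTf/2,6-lutidine gives the bis-silyl ether F9. Cross-metathesis with 2-methylbut-2-ene (Grubbs II catalyst, 40 °C) gives F3, from which the fallback of step 9 leads through F4 and F5 back to the route at 16.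

**Step 11.**
- Risk: if buffering is insufficient, phenoxide-triggered opening of ring C would cause loss of configuration and migration of the chain position on re-closure through O5. If the medium is too acidic, the tertiary allylic alcohol would ionise.
- Fallback: the fluoride step is moved in front of the stereocentre. It sets out from 16, which is desilylated with TBAF while still flat to the 5,7-dihydroxychromone F10 and acetylated (Ac2O, pyridine, rt) to the diacetate F11. The conditions of step 10 with commercial 4-acetoxy-3-methoxyphenylboronic acid pinacol ester should give the (2S)-flavanone triacetate F12. Its three aryl acetates are removed by neutral NH4OAc in aqueous methanol at rt, and the route comes back at 18.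

**Step 2.**
- Risk: the acetate may undergo ethanolysis during the slow SN2 opening at the hindered carbon. The remaining alkenes may be epoxidised by the peroxyseleninic acid that forms from the selenium by-product and H2O2.
- Fallback: oxygen is brought in by an ene reaction instead of epoxide opening. It sets out from 1. Schenck ene reaction (O2, tetraphenylporphyrin, hν, CH2Cl2, 0 °C) at the more electron-rich distal alkene gives the tertiary allylic hydroperoxide F13. The ene reaction is not regiospecific within this alkene, so a chromatographic separation has to be accepted. Reduction with PPh3 brings the route back at 5.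

## Further compounds

F1 | step 10 | racemic 5,7-bis(tert-butyldimethylsilyloxy)-2-[4-(tert-butyldimethylsilyloxy)-3-methoxyphenyl]-6-[(2E,5E)-7-hydroxy-3,7-dimethylocta-2,5-dien-1-yl]-2,3-dihydro-4H-chromen-4-one | COc1cc(C2CC(=O)c3c(cc(O[Si](C)(C)C(C)(C)C)c(C/C=C(\C)C/C=C/C(C)(C)O)c3O[Si](C)(C)C(C)(C)C)O2)ccc1O[Si](C)(C)C(C)(C)C
F2 | step 10 | (2R,4R)-cis-flavan-4-ol derived from the (2R)-enantiomer of F1 | COc1cc([C@H]2C[C@@H](O)c3c(cc(O[Si](C)(C)C(C)(C)C)c(C/C=C(\C)C/C=C/C(C)(C)O)c3O[Si](C)(C)C(C)(C)C)O2)ccc1O[Si](C)(C)C(C)(C)C
F3 | step 9 | 5,7-bis(tert-butyldimethylsilyloxy)-6-(3-methylbut-2-en-1-yl)-4H-chromen-4-one | O=c1ccoc2cc(O[Si](C)(C)C(C)(C)C)c(CC=C(C)C)c(O[Si](C)(C)C(C)(C)C)c12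
F4 | step 9 | 5,7-bis(tert-butyldimethylsilyloxy)-6-[(2E)-4-hydroxy-3-methylbut-2-en-1-yl]-4H-chromen-4-one | O=c1ccoc2cc(O[Si](C)(C)C(C)(C)C)c(C/C=C(\C)CO)c(O[Si](C)(C)C(C)(C)C)c12
F5 | step 9 | (2E)-4-[5,7-bis(tert-butyldimethylsilyloxy)-4-oxo-4H-chromen-6-yl]-2-methylbut-2-en-1-yl acetate | O=c1ccoc2cc(O[Si](C)(C)C(C)(C)C)c(C/C=C(\C)COC(C)=O)c(O[Si](C)(C)C(C)(C)C)c12
F6 | step 9 | (E)-2-methyl-4-(tributylstannyl)but-3-en-2-ol | CCCC[Sn](CCCC)(CCCC)/C=C/C(C)(C)O
F7 | step 6 | 5-(allyloxy)-7-(tert-butyldimethylsilyloxy)-4H-chromen-4-one | O=c1ccoc2cc(O[Si](C)(C)C(C)(C)C)cc(OCC=C)c12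
F8 | step 6 | 6-allyl-7-(tert-butyldimethylsilyloxy)-5-hydroxy-4H-chromen-4-one | O=c1ccoc2cc(O[Si](C)(C)C(C)(C)C)c(CC=C)c(O)c12
F9 | step 6 | 6-allyl-5,7-bis(tert-butyldimethylsilyloxy)-4H-chromen-4-one | O=c1ccoc2cc(O[Si](C)(C)C(C)(C)C)c(CC=C)c(O[Si](C)(C)C(C)(C)C)c12
F10 | step 11 | 5,7-dihydroxy-6-[(2E,5E)-7-hydroxy-3,7-dimethylocta-2,5-dien-1-yl]-4H-chromen-4-one | O=c1ccoc2cc(O)c(C/C=C(\C)C/C=C/C(C)(C)O)c(O)c12
F11 | step 11 | 6-[(2E,5E)-7-hydroxy-3,7-dimethylocta-2,5-dien-1-yl]-4-oxo-4H-chromene-5,7-diyl diacetate | O=c1ccoc2cc(OC(C)=O)c(C/C=C(\C)C/C=C/C(C)(C)O)c(OC(C)=O)c12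
F12 | step 11 | (2S)-2-(4-acetoxy-3-methoxyphenyl)-6-[(2E,5E)-7-hydroxy-3,7-dimethylocta-2,5-dien-1-yl]-4-oxo-2,3-dihydro-4H-chromene-5,7-diyl diacetate | COc1cc([C@@H]2CC(=O)c3c(cc(OC(C)=O)c(C/C=C(\C)C/C=C/C(C)(C)O)c3OC(C)=O)O2)ccc1OC(C)=O
F13 | step 2 | (2E,5E)-7-hydroperoxy-3,7-dimethylocta-2,5-dien-1-yl acetate | CC(=O)OC/C=C(\C)C/C=C/C(C)(C)OO
A1 | alternative 1 | (E)-2',4',6',4-tetrahydroxy-3-methoxy-3'-[(2E,5E)-7-hydroxy-3,7-dimethylocta-2,5-dien-1-yl]chalcone | COc1cc(/C=C/C(=O)c2c(O)cc(O)c(C/C=C(\C)C/C=C/C(C)(C)O)c2O)ccc1O
A2 | alternative 2 | 1-[2-{[(2E,5E)-7-hydroxy-3,7-dimethylocta-2,5-dien-1-yl]oxy}-4,6-bis(methoxymethoxy)phenyl]ethanone | CC(=O)c1c(OCOC)cc(OCOC)cc1OC/C=C(\C)C/C=C/C(C)(C)O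
A3 | alternative 2 | 1-[6-hydroxy-3-[(5E)-7-hydroxy-3,7-dimethylocta-2,5-dien-1-yl]-2,4-bis(methoxymethoxy)phenyl]ethanone (2E/2Z mixture) | CC(=O)c1c(O)cc(OCOC)c(CC=C(C)C/C=C/C(C)(C)O)c1OCOC
A4 | alternative 3 | (2S)-5-bromo-2-[4-(tert-butyldimethylsilyloxy)-3-methoxyphenyl]-2,3-dihydro-4H-pyran-4-one | COc1cc([C@@H]2CC(=O)C(Br)=CO2)ccc1O[Si](C)(C)C(C)(C)C
A5 | alternative 3 | 1-methoxy-1,3-bis(trimethylsilyloxy)-2-[(2E,5E)-3,7-dimethyl-7-(trimethylsilyloxy)octa-2,5-dien-1-yl]buta-1,3-diene | C=C(O[Si](C)(C)C)C(C/C=C(\C)C/C=C/C(C)(C)O[Si](C)(C)C)=C(OC)O[Si](C)(C)C
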